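**Retrosynthetic overview**
- The target is read as the cis (3S,4S) lactone. The last bond made is the C6–O geranyl ether, by alkylating the non-chelated 6-OH of the 4-acetoxy-6,8-dihydroxy lactone.
- Key disconnection: the C4–O bond goes back to the benzylic C4–H of an (S)-3-methyl-3,4-dihydroisocoumarin. A retentive C–H hydroxylation sets C4 cis to the 3-methyl group; O-acetylation follows.
- Ring B (the lactone) is the only ring formed; ring A (the benzene ring) is bought. Ring B comes from an aryl carboxylic acid and (S)-propylene oxide by carboxylate-directed C–H alkylation and lactonisation, so C3 comes from the epoxide.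
- The aryl acid comes from 5-bromo-2,4-dihydroxybenzoic acid by C–O coupling with methoxide and acetylation of the phenols.

Assumption: reagents that put non-hydrogen atoms into a product are numbered as starting materials; catalysts, bases and solvents are not numbered.

**Step 1**
Reactants: 1 5-bromo-2,4-dihydroxybenzoic acid; 2 sodium methoxide
Product: 3 2,4-dihydroxy-5-methoxybenzoic acid
Conditions: NaOMe (6 equiv), CuBr (10 mol%), MeOH/DMF, 110 °C, N2, 16 h; then aq. HCl, 0 °C
Reagents that add atoms: sodium methoxide (2), C[O-].[Na+]
Why: Ullmann-type copper-catalysed C–O coupling, in which the bromide ortho to a phenoxide is exchanged for methoxide (as in the conversion of 5-bromovanillin into syringaldehyde) while the polyanionic substrate resists decarboxylation; no stereocentre is involved.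

**Step 2**
Reactants: 3 2,4-dihydroxy-5-methoxybenzoic acid; 4 acetic anhydride
Product: 5 2,4-diacetoxy-5-methoxybenzoic acid
Conditions: Ac2O (4 equiv), H2SO4 (cat.), 60 °C, 1 h; then H2O, 0 °C
Reagents that add atoms: acetic anhydride (4), CC(=O)OC(C)=O
Why: Acid-catalysed phenol O-acetylation (aspirin-type) esterifies both phenols and leaves the carboxylic acid free after the aqueous quench, giving oxidation-resistant aryl acetates that can later be removed without touching an alkyl acetate.

**Step 3**
Reactants: 5 2,4-diacetoxy-5-methoxybenzoic acid; 6 (S)-propylene oxide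
Product: 8 (3S)-6,8-diacetoxy-5-methoxy-3-methylisochroman-1-one, via hydroxy acid 7 (not isolated)
Conditions: Pd(OAc)2 (10 mol%), Ac-Val-OH (20 mol%), KOAc (1 equiv), (S)-propylene oxide (3 equiv), HFIP (1,1,1,3,3,3-hexafluoropropan-2-ol), 60 °C, sealed tube, 24 h
Reagents that add atoms: (S)-propylene oxide (6), C[C@H]1CO1
Why: Carboxylate-directed ortho C–H palladation at the only free ortho position, SN2-type opening of the epoxide at its CH2 end by the aryl–palladium bond and lactonisation of the hydroxy acid (the known C–H alkylation of benzoic acids with epoxides under divalent palladium) build ring B; the C–O bond at the stereocentre of 6 is never broken, so C3 is S.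

**Step 4**
Reactants: 8 (3S)-6,8-diacetoxy-5-methoxy-3-methylisochroman-1-one; 9 hydrogen peroxide
Product: 10 (3S,4S)-6,8-diacetoxy-4-hydroxy-5-methoxy-3-methylisochroman-1-one
Conditions: [Mn(OTf)2(pdp)] (2 mol%, whichever enantiomer is matched to 8; pdp = 1,1'-bis(pyridin-2-ylmethyl)-2,2'-bipyrrolidine), AcOH (5 equiv), H2O2 (50% aq., 1.5 equiv, added over 1 h), HFIP, 0 °C
Reagents that add atoms: hydrogen peroxide (9), OO
Why: Proposed new method: substrate-controlled, stereoretentive benzylic C(sp3)–H hydroxylation of a 3,4-dihydroisocoumarin. The electrophilic pentavalent manganese-oxo species formed from the catalyst, H2O2 and AcOH abstracts the pseudoaxial C4–H, the only C–H aligned with the arene π-system (the pseudoequatorial one lies in the ring plane beside the 5-OMe group); in the half-chair with the 3-methyl group pseudoequatorial this hydrogen is cis to the methyl group, so fast hydroxyl rebound on the same face should give the 4S alcohol with OH pseudoaxial and cis to 3-Me; the C4–H that remains is the misaligned one and HFIP hydrogen-bonds the alcohol, which together should suppress over-oxidation to the ketone, while the aryl acetates keep the arene electron-poor; the closest known reaction type is manganese- or iron-catalysed (pdp-type) benzylic and aliphatic C–H hydroxylation with H2O2 in fluorinated alcohols, not yet shown on dihydroisocoumarins or with this cis selectivity.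

**Step 5**
Reactants: 10 (3S,4S)-6,8-diacetoxy-4-hydroxy-5-methoxy-3-methylisochroman-1-one; 4 acetic anhydride
Product: 11 (3S,4S)-4,6,8-triacetoxy-5-methoxy-3-methylisochroman-1-one
Conditions: Ac2O (3 equiv), pyridine (5 equiv), DMAP (10 mol%), CH2Cl2, 0 °C → rt
Reagents that add atoms: acetic anhydride (4), CC(=O)OC(C)=O
Why: DMAP-catalysed O-acylation of the secondary benzylic alcohol breaks no bond to C4, so the 3S,4S configuration is kept.

**Step 6**
Reactants: 11 (3S,4S)-4,6,8-triacetoxy-5-methoxy-3-methylisochroman-1-one; 12 geranyl bromide
Product: 14 (3S,4S)-4-acetoxy-6-geranyloxy-8-hydroxy-5-methoxy-3-methylisochroman-1-one, via free diphenol 13 (not isolated)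
Conditions: pyrrolidine (2.1 equiv), DMF, 0 °C, 30 min; then K2CO3 (1.5 equiv), geranyl bromide (1.2 equiv), 0 °C → rt, 6 h
Reagents that add atoms: geranyl bromide (12), BrC/C=C(\C)CCC=C(C)C
Why: Pyrrolidine aminolyses aryl acetates far faster than the secondary alkyl acetate or the lactone, and in the freed diphenol the 8-OH is locked in a hydrogen bond to the lactone carbonyl, so the K2CO3-mediated Williamson etherification (SN2 at the primary allylic bromide, E-geometry retained) takes place at the more acidic 6-OH and gives the target with both stereocentres untouched.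

**Compound list**
1 | 5-bromo-2,4-dihydroxybenzoic acid | OC(=O)c1cc(Br)c(O)cc1O | starting material
2 | sodium methoxide | C[O-].[Na+] | starting material
3 | 2,4-dihydroxy-5-methoxybenzoic acid | COc1cc(C(=O)O)c(O)cc1O | intermediate
4 | acetic anhydride | CC(=O)OC(C)=O | starting material
5 | 2,4-diacetoxy-5-methoxybenzoic acid | COc1cc(C(=O)O)c(OC(C)=O)cc1OC(C)=O | intermediate
6 | (S)-propylene oxide, (S)-2-methyloxirane | C[C@H]1CO1 | starting material
7 | 2,4-diacetoxy-6-[(2S)-2-hydroxypropyl]-5-methoxybenzoic acid (not isolated) | COc1c(OC(C)=O)cc(OC(C)=O)c(C(=O)O)c1C[C@H](C)O | intermediate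
8 | (3S)-6,8-diacetoxy-5-methoxy-3-methylisochroman-1-one (3,4-dihydroisocoumarin) | COc1c(OC(C)=O)cc(OC(C)=O)c2c1C[C@H](C)OC2=O | intermediate
9 | hydrogen peroxide | OO | starting material
10 | (3S,4S)-6,8-diacetoxy-4-hydroxy-5-methoxy-3-methylisochroman-1-one (4-OH cis to 3-Me) | COc1c(OC(C)=O)cc(OC(C)=O)c2c1[C@H](O)[C@H](C)OC2=O | intermediate
11 | (3S,4S)-4,6,8-triacetoxy-5-methoxy-3-methylisochroman-1-one | COc1c(OC(C)=O)cc(OC(C)=O)c2c1[C@H](OC(C)=O)[C@H](C)OC2=O | intermediate
12 | geranyl bromide, (2E)-1-bromo-3,7-dimethylocta-2,6-diene | BrC/C=C(\C)CCC=C(C)C | starting material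
13 | (3S,4S)-4-acetoxy-6,8-dihydroxy-5-methoxy-3-methylisochroman-1-one (not isolated) | COc1c(O)cc(O)c2c1[C@H](OC(C)=O)[C@H](C)OC2=O | intermediate
14 | (3S,4S)-4-acetoxy-6-{[(2E)-3,7-dimethylocta-2,6-dien-1-yl]oxy}-8-hydroxy-5-methoxy-3-methylisochroman-1-one (CNP0251645.1; 4-OAc cis to 3-Me) | COc1c(OC/C=C(\C)CCC=C(C)C)cc(O)c2c1[C@H](OC(C)=O)[C@H](C)OC2=O | target

**Step count and risks**
Total steps: 6. Longest linear sequence: 6 steps (1 → 14).

The three steps most likely to fail:

Step 3. The C–H bond to be palladated sits between the carboxylate and the 5-OMe group, and the 2-acetoxy group may be lost in HFIP (a crude re-acetylation would repair that). The fallback sets out from 5 and comes back at 8. Carboxylate-directed C–H allylation with allyl acetate ([RuCl2(p-cymene)]2, K3PO4, MeCN, 50 °C; this metal accepts methoxy-flanked positions and needs no HFIP) gives 2,4-diacetoxy-6-allyl-5-methoxybenzoic acid F1. Wacker-type oxidative lactonisation (PdCl2(MeCN)2 cat., 1,4-benzoquinone, Na2CO3, THF) gives the achiral 6,8-diacetoxy-5-methoxy-3-methyl-1H-isochromen-1-one F2. Enantioselective hydrogenation of its C3=C4 bond (Ru(cod)(2-methylallyl)2, the chiral N-heterocyclic carbene SINpEt from SINpEt·HBF4 and KOtBu, H2, using the ligand antipode that gives 3S) returns 8, so C3 then comes from catalysis instead of from the epoxide.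

Step 4 (the proposed new step). It may give low conversion, ketone, or too little cis selectivity; trying each enantiomer of the catalyst is only a change of conditions. The fallback uses known chemistry, sets out from 8 and comes back at 10. Benzylic oxidation (CrO3 cat., H5IO6, MeCN, rt) gives (3S)-6,8-diacetoxy-5-methoxy-3-methylisochromane-1,4-dione F3, in which C3 is epimerisable. Noyori–Ikariya transfer hydrogenation under dynamic kinetic resolution (RuCl[(R,R)-TsDPEN](p-cymene), HCO2H/Et3N 5:2, rt) reduces C4 from the face set by the catalyst and funnels both C3 epimers into the cis alcohol 10 (3S,4S). Any aryl acetate lost here is restored in step 5.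

Step 6. The one-pot sequence risks loss of the 4-acetate, alkylation at O8, or C-alkylation at C7. The fallback sets out from 11 and comes back at 14. NH4OAc in aqueous MeOH at rt cleaves only the aryl acetates, and the diphenol 13 is isolated. Mitsunobu etherification with geraniol (PPh3, DIAD, THF, 0 °C) then alkylates only the more acidic, non-chelated 6-OH under neutral conditions. Compounds outside the list on this path: none F0.

**Further compounds**
F1 | step 3 | 2,4-diacetoxy-6-allyl-5-methoxybenzoic acid | COc1c(OC(C)=O)cc(OC(C)=O)c(C(=O)O)c1CC=C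
F2 | step 3 | 6,8-diacetoxy-5-methoxy-3-methyl-1H-isochromen-1-one | COc1c(OC(C)=O)cc(OC(C)=O)c2c1C=C(C)OC2=O
F3 | step 4 | (3S)-6,8-diacetoxy-5-methoxy-3-methylisochromane-1,4-dione | COc1c(OC(C)=O)cc(OC(C)=O)c2c1C(=O)[C@H](C)OC2=O
F0 | step 6 | none | none
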